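**Strategy.** Ring B (C5–C6–C7–C8–C9–C10) is cut into two three-carbon units: the β-cyclogeranyl allyl cation (C6–C5–C10, ring A intact) as 1,3-dielectrophile and an acetoacetate (C7–C8–C9, ester carbon = C11) as 1,3-dinucleophile. In one operation the bis-silyl dienol ether of (−)-8-phenylmenthyl acetoacetate is alkylated at C7 by the allylic terminus C6, and the C5=C10 olefin is then protonated so that enol carbon C9 closes onto tertiary C10, as in the biosynthetic B-ring closure. The step exploits the allylic C6/tertiary C10 pair of ring A; the auxiliary fixes quaternary C10 and the trans C5–H. The C8 oxygen is then exchanged for methyl, and B-alkyl Suzuki coupling and iodo-acid/alkyne lactonisation add the side chain.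

Key step: step 5

Remark: drimane numbering is used (ring carbons C1–C10, C11 on C9, chain C12–C15, lactone C16–C19); the target is (5S,10S), 13E, 15Z, and the sense of induction by the (1R,2S,5R) auxiliary is assigned from the stacking model given in step 5.

Step 1
Reactants: 1 β-cyclocitral
Product: 2 β-cyclogeraniol
Conditions: NaBH4, MeOH, 0 °C
Reagents that add atoms: none
Why: Borohydride 1,2-reduction of the enal should give the allylic alcohol, since conjugate reduction at the fully substituted β-carbon does not compete.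

Step 2
Reactants: 2 β-cyclogeraniol
Product: 3 β-cyclogeranyl acetate
Conditions: Ac2O, pyridine, DMAP (cat.), CH2Cl2, 0 → 25 °C
Reagents that add atoms: acetic anhydride CC(=O)OC(C)=O
Why: DMAP-catalysed acylation of the primary allylic alcohol gives the acetate that serves as the ionisable leaving group.

Step 3
Reactants: 4 (−)-8-phenylmenthol; 5 diketene–acetone adduct (2,2,6-trimethyl-4H-1,3-dioxin-4-one)
Product: 7 acetoacetate ester of (−)-8-phenylmenthol, via acetylketene 6 (not isolated)
Conditions: xylene, 140 °C, acetone distilled off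
Reagents that add atoms: none
Why: Thermal retro-[4+2] fragmentation of the dioxinone releases acetylketene, which acylates the hindered secondary alcohol (acetoacetylation) without creating a stereocentre.

Step 4
Reactants: 7 acetoacetate ester of (−)-8-phenylmenthol
Product: 8 bis-silyl dienol ether of 7 [1-(8-phenylmenthyloxy)-1,3-bis(trimethylsilyloxy)buta-1,3-diene]
Conditions: TMSOTf (2.2 equiv), Et3N (2.5 equiv), Et2O, 0 → 25 °C
Reagents that add atoms: trimethylsilyl trifluoromethanesulfonate C[Si](C)(C)OS(=O)(=O)C(F)(F)F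
Why: Soft enolisation and double O-silylation of the β-keto ester gives the 1,3-bis(silyloxy)diene, the neutral equivalent of the acetoacetate dianion; its ketene acetal geometry is immaterial.

Step 5
Reactants: 3 β-cyclogeranyl acetate; 8 bis-silyl dienol ether of 7
Product: 10 (−)-8-phenylmenthyl (1R,4aS,8aS)-5,5,8a-trimethyl-2-oxodecahydronaphthalene-1-carboxylate, via silyl enol ether 9 (not isolated)
Conditions: TMSOTf (0.2 equiv), CH2Cl2, −78 → −40 °C; then SnCl4, CF3CO2H, −78 → −20 °C
Reagents that add atoms: none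
Why: Proposed new method: a domino formal [3+3] annulation in which silyl triflate ionises acetate 3 to the β-cyclogeranyl cation, whose primary terminus C6 is captured by the terminal carbon C7 of diene 8 (vinylogous Mukaiyama-type SN1 alkylation) to give silyl enol ether 9, after which the SnCl4/CF3CO2H Lewis-acid-assisted Brønsted acid protonates the C5=C10 olefin at C5 and the SnCl3-chelated enol attacks the tertiary C10 cation through C9. The closest known reactions are the Lewis-acid γ-alkylation of 1,3-bis(silyloxy)dienes with SN1-active electrophiles and the SnCl4-mediated cation–olefin cyclisation of olefinic β-keto esters to trans-decalones; their union in one flask and the auxiliary-controlled absolute sense are new. Ring B closes in a 6-endo-trig (enol-endo) cation–olefin mode through a chair transition state. C10 is set by the auxiliary, whose phenyl ring stacks over one face of the planar chelated enolate so that C10 bonds to the open face; C5 is set by the chair closure that places H5 and the C10 methyl trans-diaxial, while reversible protonation returns mismatched cations to the olefin; C9 settles with the ester equatorial and is erased in step 6. The step needs terminal over internal attack of the diene (secured by the more nucleophilic terminal CH2), attack at C6 rather than C10 of the allyl cation (primary versus tertiary terminus), six- over five-membered closure (tertiary C10 cation, chair) and facial control (auxiliary; any minor diastereomer is separable because it is not an enantiomer).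

Step 6
Reactants: 10 bicyclic β-keto ester
Product: 11 enol triflate, (−)-8-phenylmenthyl (4aS,8aS)-5,5,8a-trimethyl-2-(trifluoromethylsulfonyloxy)-3,4,4a,5,6,7,8,8a-octahydronaphthalene-1-carboxylate
Conditions: NaH, Et2O, 0 °C; then Tf2O, −78 → 0 °C
Reagents that add atoms: trifluoromethanesulfonic anhydride O=S(=O)(OS(=O)(=O)C(F)(F)F)C(F)(F)F
Why: Deprotonation at C9 between the two carbonyls and O-sulfonylation of the enolate gives the C8 vinyl triflate regiospecifically.

Step 7
Reactants: 11 enol triflate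
Product: 12 (−)-8-phenylmenthyl drim-8-en-11-oate [(4aS,8aS)-2,5,5,8a-tetramethyl-3,4,4a,5,6,7,8,8a-octahydronaphthalene-1-carboxylate]
Conditions: MeMgBr, Fe(acac)3 (5 mol%), THF/NMP, −30 °C
Reagents that add atoms: methylmagnesium bromide C[Mg]Br
Why: Iron-catalysed Kumada-type cross-coupling of the β-triflyloxy enoate installs the C8 methyl and fixes the tetrasubstituted C8=C9 olefin without attack on the hindered ester.

Step 8
Reactants: 12 (−)-8-phenylmenthyl drim-8-en-11-oate
Product: 13 drim-8-en-11-ol {[(4aS,8aS)-2,5,5,8a-tetramethyl-3,4,4a,5,6,7,8,8a-octahydronaphthalen-1-yl]methanol}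
Conditions: DIBAL-H (excess), toluene, −78 → 25 °C; aq. Rochelle salt
Reagents that add atoms: none
Why: Hydride 1,2-reduction of the hindered enoate releases the C11 allylic alcohol and returns auxiliary 4 for reuse.

Step 9
Reactants: 13 drim-8-en-11-ol
Product: 14 drim-8-en-11-al [(4aS,8aS)-2,5,5,8a-tetramethyl-3,4,4a,5,6,7,8,8a-octahydronaphthalene-1-carbaldehyde]
Conditions: activated MnO2, CH2Cl2, 25 °C
Reagents that add atoms: none
Why: Manganese dioxide oxidises the allylic alcohol selectively to the enal and leaves the tetrasubstituted olefin untouched.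

Step 10
Reactants: 14 drim-8-en-11-al
Product: 15 diene, (4aS,8aS)-1-ethenyl-2,5,5,8a-tetramethyl-3,4,4a,5,6,7,8,8a-octahydronaphthalene
Conditions: Ph3PCH3Br, KOtBu, THF, 0 → 25 °C
Reagents that add atoms: methyltriphenylphosphonium bromide C[P+](c1ccccc1)(c1ccccc1)c1ccccc1.[Br-]
Why: Wittig methylenation of the hindered enal with the small unstabilised ylide adds C12 as a terminal vinyl group.

Step 11
Reactants: 16 trimethylsilylpropynal [3-(trimethylsilyl)prop-2-ynal]; 17 ethyl (triphenylphosphoranylidene)acetate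
Product: 19 ethyl (Z)-2-iodo-5-(trimethylsilyl)pent-2-en-4-ynoate, via iodo ylide 18 (not isolated)
Conditions: 17, NIS, CH2Cl2, −20 °C; then 16, −20 → 25 °C
Reagents that add atoms: N-iodosuccinimide O=C1CCC(=O)N1I
Why: Iodination of the stabilised ylide followed by Wittig olefination of the ynal (one-pot halogenation–Wittig) should give mainly the Z-α-iodo enoate, the ester ending trans to the alkynyl group as usual for stabilised ylides.

Step 12
Reactants: 19 ethyl (Z)-2-iodo-5-(trimethylsilyl)pent-2-en-4-ynoate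
Product: 20 (Z)-2-iodo-5-(trimethylsilyl)pent-2-en-4-yn-1-ol
Conditions: DIBAL-H (2.2 equiv), CH2Cl2, −78 °C
Reagents that add atoms: none
Why: DIBAL-H reduces the ester to the primary allylic alcohol at low temperature without touching the vinyl iodide, the silylalkyne or the olefin geometry.

Step 13
Reactants: 15 diene; 20 (Z)-2-iodo-5-(trimethylsilyl)pent-2-en-4-yn-1-ol
Product: 23 (E)-2-{2-[(4aS,8aS)-2,5,5,8a-tetramethyl-3,4,4a,5,6,7,8,8a-octahydronaphthalen-1-yl]ethyl}pent-2-en-4-yn-1-ol, via alkylborane 21 (not isolated), via silylated enynol 22 (not isolated)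
Conditions: 9-BBN, THF, 0 → 25 °C; then 20, PdCl2(dppf) (cat.), AsPh3, Cs2CO3, DMF/H2O, 25 °C; then K2CO3 (cat.), MeOH, 25 °C
Reagents that add atoms: none
Why: 9-BBN adds only to the terminal vinyl group (boron at C12), and B-alkyl Suzuki–Miyaura coupling with Z-vinyl iodide 20 forms C12–C13 with retention of geometry, so the hydroxymethyl group stays trans to the alkynyl group; carbonate in methanol then removes the alkyne silyl group.

Step 14
Reactants: 24 but-2-ynoic acid
Product: 25 (Z)-3-iodobut-2-enoic acid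
Conditions: NaI, AcOH, 110 °C
Reagents that add atoms: sodium iodide [Na+].[I-]
Why: Anti-hydroiodination of the ynoic acid by HI generated in situ gives the Z-β-iodo acid stereoselectively.

Step 15
Reactants: 23 terminal enynol; 25 (Z)-3-iodobut-2-enoic acid
Product: 27 target, (5Z)-5-{(2E)-3-(hydroxymethyl)-5-[(4aS,8aS)-2,5,5,8a-tetramethyl-3,4,4a,5,6,7,8,8a-octahydronaphthalen-1-yl]pent-2-en-1-ylidene}-4-methylfuran-2(5H)-one, via enynoic acid 26 (not isolated)
Conditions: Pd(PPh3)4 (5 mol%), CuI (10 mol%), Et3N, MeCN, 25 °C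
Reagents that add atoms: none
Why: Sonogashira coupling gives the Z-enynoic acid, whose carboxylate adds anti across the metal-activated alkyne in a 5-exo-dig lactonisation, which should give the Z-γ-ylidene butenolide with the chain cis to the ring oxygen.

**Compound list**

1 | β-cyclocitral (2,6,6-trimethylcyclohex-1-ene-1-carbaldehyde) | CC1=C(C=O)C(C)(C)CCC1 | starting material
2 | β-cyclogeraniol [(2,6,6-trimethylcyclohex-1-en-1-yl)methanol] | CC1=C(CO)C(C)(C)CCC1 | intermediate
3 | β-cyclogeranyl acetate | CC(=O)OCC1=C(C)CCCC1(C)C | intermediate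
4 | (−)-8-phenylmenthol [(1R,2S,5R)-5-methyl-2-(2-phenylpropan-2-yl)cyclohexan-1-ol] | C[C@@H]1CC[C@H]([C@@H](C1)O)C(C)(C)c2ccccc2 | starting material
5 | diketene–acetone adduct (2,2,6-trimethyl-4H-1,3-dioxin-4-one) | CC1=CC(=O)OC(C)(C)O1 | starting material
6 | acetylketene | CC(=O)C=C=O | intermediate
7 | (1R,2S,5R)-5-methyl-2-(2-phenylpropan-2-yl)cyclohexyl 3-oxobutanoate | C[C@@H]1CC[C@H]([C@@H](C1)OC(=O)CC(C)=O)C(C)(C)c2ccccc2 | intermediate
8 | 1-[(1R,2S,5R)-8-phenylmenthyloxy]-1,3-bis(trimethylsilyloxy)buta-1,3-diene (ketene acetal geometry not defined) | C[C@@H]1CC[C@H]([C@@H](C1)OC(O[Si](C)(C)C)=CC(=C)O[Si](C)(C)C)C(C)(C)c2ccccc2 | intermediate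
9 | (1R,2S,5R)-8-phenylmenthyl 3-(trimethylsilyloxy)-5-(2,6,6-trimethylcyclohex-1-en-1-yl)pent-2-enoate (enol ether geometry not defined) | C[C@@H]1CC[C@H]([C@@H](C1)OC(=O)C=C(CCC3=C(C)CCCC3(C)C)O[Si](C)(C)C)C(C)(C)c2ccccc2 | intermediate
10 | (1R,2S,5R)-8-phenylmenthyl (1R,4aS,8aS)-5,5,8a-trimethyl-2-oxodecahydronaphthalene-1-carboxylate (trans-fused, ester equatorial) | C[C@@H]1CC[C@H]([C@@H](C1)OC(=O)[C@H]3C(=O)CC[C@H]4C(C)(C)CCC[C@]34C)C(C)(C)c2ccccc2 | intermediate
11 | (1R,2S,5R)-8-phenylmenthyl (4aS,8aS)-5,5,8a-trimethyl-2-(trifluoromethylsulfonyloxy)-3,4,4a,5,6,7,8,8a-octahydronaphthalene-1-carboxylate | C[C@@H]1CC[C@H]([C@@H](C1)OC(=O)C3=C(OS(=O)(=O)C(F)(F)F)CC[C@H]4C(C)(C)CCC[C@]34C)C(C)(C)c2ccccc2 | intermediate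
12 | (1R,2S,5R)-8-phenylmenthyl (4aS,8aS)-2,5,5,8a-tetramethyl-3,4,4a,5,6,7,8,8a-octahydronaphthalene-1-carboxylate | C[C@@H]1CC[C@H]([C@@H](C1)OC(=O)C3=C(C)CC[C@H]4C(C)(C)CCC[C@]34C)C(C)(C)c2ccccc2 | intermediate
13 | [(4aS,8aS)-2,5,5,8a-tetramethyl-3,4,4a,5,6,7,8,8a-octahydronaphthalen-1-yl]methanol (drim-8-en-11-ol) | OCC1=C(C)CC[C@H]2C(C)(C)CCC[C@]12C | intermediate
14 | (4aS,8aS)-2,5,5,8a-tetramethyl-3,4,4a,5,6,7,8,8a-octahydronaphthalene-1-carbaldehyde | O=CC1=C(C)CC[C@H]2C(C)(C)CCC[C@]12C | intermediate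
15 | (4aS,8aS)-1-ethenyl-2,5,5,8a-tetramethyl-3,4,4a,5,6,7,8,8a-octahydronaphthalene | C=CC1=C(C)CC[C@H]2C(C)(C)CCC[C@]12C | intermediate
16 | 3-(trimethylsilyl)prop-2-ynal | C[Si](C)(C)C#CC=O | starting material
17 | ethyl (triphenylphosphoranylidene)acetate | CCOC(=O)C=P(c1ccccc1)(c1ccccc1)c1ccccc1 | starting material
18 | ethyl iodo(triphenylphosphoranylidene)acetate | CCOC(=O)C(I)=P(c1ccccc1)(c1ccccc1)c1ccccc1 | intermediate
19 | ethyl (Z)-2-iodo-5-(trimethylsilyl)pent-2-en-4-ynoate | CCOC(=O)/C(I)=C/C#C[Si](C)(C)C | intermediate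
20 | (Z)-2-iodo-5-(trimethylsilyl)pent-2-en-4-yn-1-ol | OC/C(I)=C/C#C[Si](C)(C)C | intermediate
21 | 9-{2-[(4aS,8aS)-2,5,5,8a-tetramethyl-3,4,4a,5,6,7,8,8a-octahydronaphthalen-1-yl]ethyl}-9-borabicyclo[3.3.1]nonane | B1(CCC3=C(C)CC[C@H]4C(C)(C)CCC[C@]34C)C2CCCC1CCC2 | intermediate
22 | (E)-2-{2-[(4aS,8aS)-2,5,5,8a-tetramethyl-3,4,4a,5,6,7,8,8a-octahydronaphthalen-1-yl]ethyl}-5-(trimethylsilyl)pent-2-en-4-yn-1-ol | C[Si](C)(C)C#C/C=C(/CO)CCC1=C(C)CC[C@H]2C(C)(C)CCC[C@]12C | intermediate
23 | (E)-2-{2-[(4aS,8aS)-2,5,5,8a-tetramethyl-3,4,4a,5,6,7,8,8a-octahydronaphthalen-1-yl]ethyl}pent-2-en-4-yn-1-ol | C#C/C=C(/CO)CCC1=C(C)CC[C@H]2C(C)(C)CCC[C@]12C | intermediate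
24 | but-2-ynoic acid | CC#CC(=O)O | starting material
25 | (Z)-3-iodobut-2-enoic acid | C/C(I)=C/C(=O)O | intermediate
26 | (2Z,6E)-7-(hydroxymethyl)-3-methyl-9-[(4aS,8aS)-2,5,5,8a-tetramethyl-3,4,4a,5,6,7,8,8a-octahydronaphthalen-1-yl]nona-2,6-dien-4-ynoic acid | C/C(=C/C(=O)O)C#C/C=C(/CO)CCC1=C(C)CC[C@H]2C(C)(C)CCC[C@]12C | intermediate
27 | (5Z)-5-{(2E)-3-(hydroxymethyl)-5-[(4aS,8aS)-2,5,5,8a-tetramethyl-3,4,4a,5,6,7,8,8a-octahydronaphthalen-1-yl]pent-2-en-1-ylidene}-4-methylfuran-2(5H)-one | CC1=CC(=O)O/C1=C\C=C(\CO)CCC1=C(C)CC[C@H]2C(C)(C)CCC[C@]12C | target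

**Step count.** Total: 15 steps. Longest linear sequence: 10 steps (3, 4, 5, 6, 7, 8, 9, 10, 13, 15; the branch through steps 1 and 2 is equally long).

**Steps most likely to fail**

Step 5 (proposed new method). The allyl cation may lose a proton, or the dienol ether may be protodesilylated, before the C6–C7 bond forms. The second stage may close through the shielded enolate face or in a five-membered spiro mode, and facial discrimination by the auxiliary may be insufficient. The fallback uses known chemistry and sets out from 2 and 7. Alcohol 2 is converted with PBr3 (Et2O, −10 °C) into β-cyclogeranyl bromide F1. F1 alkylates the terminal carbon of the dianion of 7 (NaH, then n-BuLi, THF, 0 °C) in an SN2 reaction to give the open-chain olefinic keto ester, 8-phenylmenthyl 3-oxo-5-(2,6,6-trimethylcyclohex-1-en-1-yl)pentanoate F2. F2 is isolated and cyclised separately with SnCl4 in moist CH2Cl2, the established cation–olefin closure of such keto esters. This gives 10 together with its (1S,4aR,8aR)-decalone diastereomer F3, from which 10 is separated by chromatography or crystallisation. The route is rejoined at 10.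

Step 13. Transmetalation of the alkylborane may be slow, so that β-hydride elimination or protodeboronation takes over; the Z-iodide may isomerise, or the silylalkyne may be cleaved early and then react at palladium. The fallback sets out from 15 and forms C12–C13 by enolate alkylation and C13=C14 by olefination. Hydroboration–oxidation (9-BBN; NaOH, H2O2) gives 2-[(4aS,8aS)-2,5,5,8a-tetramethyl-octahydronaphthalen-1-yl]ethanol F4. Appel iodination (I2, PPh3, imidazole) gives the primary iodide F5. Alkylation of sodium triethyl phosphonoacetate (NaH, DMF) gives the α-substituted phosphonate F6. Horner–Wadsworth–Emmons olefination with 16 (NaH, THF) gives the E-enoate F7, with the ester trans to the alkynyl group. DIBAL-H reduction then gives 22, which is desilylated as in step 13. The route is rejoined at 22.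

Step 15. The acid may close in the 6-endo-dig mode to a 2-pyranone, the ylidene geometry may scramble, or copper may promote alkyne homocoupling. The fallback sets out from 23 and 25 and separates C–C coupling from C–O closure. Acid 25 is esterified (MeI, K2CO3, DMF) to methyl (Z)-3-iodobut-2-enoate F8. Sonogashira coupling with 23 gives the dienyne methyl ester F9. Saponification (LiOH, THF/H2O) gives 26, now isolated. A separate silver(I)-catalysed cyclisation (AgNO3, acetone), a π-acid manifold that favours 5-exo-dig closure to Z-ylidene butenolides, gives 27, where the route is rejoined.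

**Further compounds**

F1 | step 5 | β-cyclogeranyl bromide | CC1=C(CBr)C(C)(C)CCC1
F2 | step 5 | (1R,2S,5R)-8-phenylmenthyl 3-oxo-5-(2,6,6-trimethylcyclohex-1-en-1-yl)pentanoate | C[C@@H]1CC[C@H]([C@@H](C1)OC(=O)CC(=O)CCC3=C(C)CCCC3(C)C)C(C)(C)c2ccccc2
F3 | step 5 | (1R,2S,5R)-8-phenylmenthyl (1S,4aR,8aR)-5,5,8a-trimethyl-2-oxodecahydronaphthalene-1-carboxylate | C[C@@H]1CC[C@H]([C@@H](C1)OC(=O)[C@@H]3C(=O)CC[C@@H]4C(C)(C)CCC[C@@]34C)C(C)(C)c2ccccc2
F4 | step 13 | 2-[(4aS,8aS)-2,5,5,8a-tetramethyl-3,4,4a,5,6,7,8,8a-octahydronaphthalen-1-yl]ethanol | OCCC1=C(C)CC[C@H]2C(C)(C)CCC[C@]12C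
F5 | step 13 | (4aS,8aS)-1-(2-iodoethyl)-2,5,5,8a-tetramethyl-3,4,4a,5,6,7,8,8a-octahydronaphthalene | ICCC1=C(C)CC[C@H]2C(C)(C)CCC[C@]12C
F6 | step 13 | ethyl 2-(diethoxyphosphoryl)-4-[(4aS,8aS)-2,5,5,8a-tetramethyl-3,4,4a,5,6,7,8,8a-octahydronaphthalen-1-yl]butanoate (epimers at C2) | CCOC(=O)C(CCC1=C(C)CC[C@H]2C(C)(C)CCC[C@]12C)P(=O)(OCC)OCC
F7 | step 13 | ethyl (E)-2-{2-[(4aS,8aS)-2,5,5,8a-tetramethyl-3,4,4a,5,6,7,8,8a-octahydronaphthalen-1-yl]ethyl}-5-(trimethylsilyl)pent-2-en-4-ynoate | CCOC(=O)/C(CCC1=C(C)CC[C@H]2C(C)(C)CCC[C@]12C)=C/C#C[Si](C)(C)C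
F8 | step 15 | methyl (Z)-3-iodobut-2-enoate | C/C(I)=C/C(=O)OC
F9 | step 15 | methyl (2Z,6E)-7-(hydroxymethyl)-3-methyl-9-[(4aS,8aS)-2,5,5,8a-tetramethyl-3,4,4a,5,6,7,8,8a-octahydronaphthalen-1-yl]nona-2,6-dien-4-ynoate | C/C(=C/C(=O)OC)C#C/C=C(/CO)CCC1=C(C)CC[C@H]2C(C)(C)CCC[C@]12C
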